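A direct plan would assemble the pyrone as a polyketide chain: two Claisen acylations would lead via keto ester A1 to the 3,5-diketo ester A2 that carries the C10 alkenyl chain, base would lactonise A2 to the 4-hydroxy-2-pyranone A3, O-methylation would give the dimethoxypyrone A4, and a radical addition of a thioacid to the terminal alkene would finish.
Weak step 1, the γ-acylation of the dianion of A1 with the long-chain ester: A2 is more acidic than A1 and quenches the dianion, so the elaborated nucleophile would be needed in excess, and the whole chain would be joined in the least reliable C–C step.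
Weak step 2, the O-methylation of A3: the vinylogous acid is ambident and would give A4 together with the isomeric 2-methoxy-4-pyranone A5, so the 4-OMe would be settled only after the ring exists, and by chromatography.
Weak step 3, the final radical hydrothiolation of A4: a radical chain with reversible thiyl addition would be run on all the material at the last step, next to an electron-rich, light-absorbing pyrone.

**Retrosynthetic overview**
- Feature used: C5=C6 of the pyrone carries two sp3 carbons (the 5-CH3 and C1′ of the chain), so C5, C6 and these two carbons are but-2-yne; C2–C3–C4 with both methoxy groups is (Z)-2,3-dimethoxyacrylic acid.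
- Key disconnection: C4–C5 and C6–O1, both formed in one Rh(III)-catalysed oxidative C–H/O–H annulation of the acid with the symmetric alkyne; this closes the only ring (step 3) from a C3 and a C4 fragment.
- Chain: C1′–C2′ by alkylation of the vinylogous anion at the 6-CH3 (the only methyl conjugated to C2=O, through C6=C5–C4=C3) with 1,9-dibromononane; the S-acetyl group enters last by SN2.
- Avoided by design: no dianion acylation (the chain enters as a cheap dihalide onto a stabilised anion), no methylation of an ambident hydroxypyrone (both OMe are fixed on the acyclic acid), no radical step.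

Key step: step 3

Assumption: the target has no stereocentre and no stereogenic double bond, so no stereocontrol is needed; the (Z) geometry of 4 and 5 only serves the C–H activation and vanishes in the ring.

**Route**

Step 1
Reactants: 1 methyl methoxyacetate; 2 methyl formate
Product: 4 methyl (Z)-2,3-dimethoxyacrylate, via sodium formyl enolate 3 (not isolated)
Conditions: NaOMe (1.2 equiv), 2 (3 equiv), THF, 0 °C → rt; then Me2SO4 (1.3 equiv), DMF, rt → 50 °C
Reagents that add atoms: dimethyl sulfate, COS(=O)(=O)OC
Why: Crossed Claisen condensation with the non-enolisable formate, followed by O-alkylation of the sodium enolate with the hard electrophile dimethyl sulfate in a dipolar solvent, should give the β-methoxyacrylate, the isomer with 3-OMe trans to the ester (C3–H cis to it) being the thermodynamically preferred one of this push–pull alkene.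

Step 2
Reactants: 4 methyl (Z)-2,3-dimethoxyacrylate
Product: 5 (Z)-2,3-dimethoxyacrylic acid
Conditions: LiOH·H2O (1.5 equiv), THF/H2O, 0 °C → rt; 1 M HCl to pH 3, 0 °C
Reagents that add atoms: lithium hydroxide, [Li+].[OH-]
Why: Ester saponification should proceed at the acyl carbon without touching the enol ether, and brief cold acidification should liberate the acid with retention of the double-bond geometry.

Step 3
Reactants: 5 (Z)-2,3-dimethoxyacrylic acid; 6 but-2-yne
Product: 7 3,4-dimethoxy-5,6-dimethyl-2H-pyran-2-one
Conditions: [Cp*RhCl2]2 (2.5 mol %), Ag2CO3 (1.0 equiv), 6 (3 equiv), DMF, 110 °C, sealed tube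
Reagents that add atoms: none
Why: Carboxylate-directed oxidative C–H/O–H annulation: the Rh(III) carboxylate of 5 should cleave the vinylic C3–H that lies cis to CO2H by concerted metalation–deprotonation to a five-membered rhodacycle, 6 should insert into the Rh–C bond to a seven-membered oxarhodacycle, and C–O reductive elimination should release 7 while Ag(I) returns Rh(I) to Rh(III). The closest known reaction type is the Rh(III)-catalysed oxidative coupling of acrylic acids with internal alkynes to α-pyrones (and of benzoic acids to isocoumarins). The pyrone ring is closed in a formal [4+2] mode, C4–C5 by migratory insertion and C6–O1 by reductive elimination, so neither ring bond is made by acyl substitution. No stereocentre is formed. The step needs regiochemistry on the alkyne and site selectivity on the acid: the first is void because 6 is symmetric, and the second is fixed because C2 of 5 carries OMe and only the C3–H is available, the (Z) geometry (or its thermal equilibration through the push–pull double bond) placing it next to the carboxylate. Both methoxy groups enter the ring as spectators, so no ambident oxygen of a formed pyrone has to be alkylated.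

Step 4
Reactants: 7 3,4-dimethoxy-5,6-dimethyl-2H-pyran-2-one; 8 1,9-dibromononane
Product: 10 6-(10-bromodecyl)-3,4-dimethoxy-5-methyl-2H-pyran-2-one, via lithiated pyrone 9 (not isolated)
Conditions: LDA (1.05 equiv), THF, −78 °C; then 8 (4 equiv), DMPU, −78 → −20 °C
Reagents that add atoms: none
Why: Vinylogous (lateral) enolate alkylation: LDA should deprotonate only the 6-CH3, whose anion is delocalised through C6=C5–C4=C3 onto the C2 carbonyl (the 5-CH3 is cross-conjugated), and the anion should react at the exocyclic carbon with the primary bromide by SN2, the excess of dibromide suppressing double substitution.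

Step 5
Reactants: 10 6-(10-bromodecyl)-3,4-dimethoxy-5-methyl-2H-pyran-2-one; 11 potassium thioacetate
Product: 12 lehualide H, S-[10-(4,5-dimethoxy-3-methyl-6-oxo-6H-pyran-2-yl)decyl] ethanethioate
Conditions: 11 (1.3 equiv), DMF, rt
Reagents that add atoms: none
Why: SN2 S-alkylation of thioacetate by the primary bromide should give the thioester directly, the weakly basic, soft nucleophile leaving the pyrone lactone and both enol ethers untouched.

**Compound list**
1 | methyl methoxyacetate | COCC(=O)OC | starting material
2 | methyl formate | COC=O | starting material
3 | sodium 2,3-dimethoxy-3-oxoprop-1-en-1-olate (configurationally labile formyl enolate) | [Na+].[O-]C=C(OC)C(=O)OC | intermediate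
4 | methyl (Z)-2,3-dimethoxyacrylate | CO/C=C(\OC)C(=O)OC | intermediate
5 | (Z)-2,3-dimethoxyacrylic acid | CO/C=C(\OC)C(=O)O | intermediate
6 | but-2-yne | CC#CC | starting material
7 | 3,4-dimethoxy-5,6-dimethyl-2H-pyran-2-one | COc1c(C)c(C)oc(=O)c1OC | intermediate
8 | 1,9-dibromononane | BrCCCCCCCCCBr | starting material
9 | [(4,5-dimethoxy-3-methyl-6-oxo-6H-pyran-2-yl)methyl]lithium (delocalised trienolate) | [Li]Cc1oc(=O)c(OC)c(OC)c1C | intermediate
10 | 6-(10-bromodecyl)-3,4-dimethoxy-5-methyl-2H-pyran-2-one | COc1c(C)c(CCCCCCCCCCBr)oc(=O)c1OC | intermediate
11 | potassium thioacetate | CC(=O)[S-].[K+] | starting material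
12 | lehualide H | COc1c(C)c(CCCCCCCCCCSC(C)=O)oc(=O)c1OC | target

Total step count: 5
Longest linear sequence: 5 steps (1 → 4 → 5 → 7 → 10 → 12)

**Steps most likely to fail**

1. Step 3, the oxidative annulation. Protodecarboxylation of the electron-rich acid at the metal carboxylate stage, or slow metalation of the donor-substituted C3–H, could outrun alkyne insertion, and the volatile alkyne may escape. The fallback replaces C–H activation by oxidative addition of a preformed C4–halogen bond. Setting out from 4, deprotonation of the C3–H cis to the ester (LiTMP, THF, −95 °C) and iodination (I2) would give methyl (E)-3-iodo-2,3-dimethoxyacrylate F1. A Larock-type Pd(0) annulation of F1 with 6 (Pd(OAc)2, Na2CO3, LiCl, DMF, 100 °C), in which the ester oxygen closes onto the vinylpalladium and the ester methyl is lost, would come back to the route at 7.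

2. Step 4, the lateral alkylation. Proton transfer from 10 to unreacted anion 9 could lead to double alkylation, the amide base could add to the pyrone ring and open it, and the delocalised, weakly nucleophilic anion could favour E2 loss of HBr from 8. The fallback reverses the polarity at C1′. Setting out from 7, Wohl–Ziegler bromination (NBS, AIBN, PhCF3, 80 °C) at the 6-methyl, the position that gives the most delocalised radical, would give 6-(bromomethyl)-3,4-dimethoxy-5-methyl-2H-pyran-2-one F2. Copper-catalysed Grignard cross-coupling (Li2CuCl4 cat., THF, −40 °C, inverse addition) with (9-chlorononyl)magnesium bromide F3, prepared from commercial 1-bromo-9-chlorononane and magnesium, would give 6-(10-chlorodecyl)-3,4-dimethoxy-5-methyl-2H-pyran-2-one F4. Displacement with 11 (NaI cat., DMF, 60 °C) would come back to the route at 12.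

3. Step 1, formylation and O-methylation. The formylation could revert (retro-Claisen) before alkylation, the ambident enolate could be C-methylated, or the geometric isomer with C3–H trans to the ester could predominate. The fallback introduces C3 at the amide-acetal oxidation level without an enolate alkylation. Setting out from 1, condensation with tert-butoxybis(dimethylamino)methane (neat, 90 °C) would give methyl (Z)-3-(dimethylamino)-2-methoxyacrylate F5. Acid-mediated exchange of the dimethylamino group for methoxy (MeOH, HC(OMe)3, TsOH, reflux) would come back to the route at 4.

**Further compounds**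
F1 | step 3 | methyl (E)-3-iodo-2,3-dimethoxyacrylate | CO/C(I)=C(\OC)C(=O)OC
F2 | step 4 | 6-(bromomethyl)-3,4-dimethoxy-5-methyl-2H-pyran-2-one | COc1c(C)c(CBr)oc(=O)c1OC
F3 | step 4 | (9-chlorononyl)magnesium bromide | ClCCCCCCCCC[Mg]Br
F4 | step 4 | 6-(10-chlorodecyl)-3,4-dimethoxy-5-methyl-2H-pyran-2-one | COc1c(C)c(CCCCCCCCCCCl)oc(=O)c1OC
F5 | step 1 | methyl (Z)-3-(dimethylamino)-2-methoxyacrylate | CN(C)/C=C(\OC)C(=O)OC
A1 | direct plan | methyl 2-methoxy-3-oxopentanoate | CCC(=O)C(OC)C(=O)OC
A2 | direct plan | methyl 2-methoxy-4-methyl-3,5-dioxopentadec-14-enoate | COC(=O)C(OC)C(=O)C(C)C(=O)CCCCCCCCC=C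
A3 | direct plan | 6-(dec-9-en-1-yl)-4-hydroxy-3-methoxy-5-methyl-2H-pyran-2-one | COc1c(O)c(C)c(CCCCCCCCC=C)oc1=O
A4 | direct plan | 6-(dec-9-en-1-yl)-3,4-dimethoxy-5-methyl-2H-pyran-2-one | COc1c(OC)c(C)c(CCCCCCCCC=C)oc1=O
A5 | direct plan | 6-(dec-9-en-1-yl)-2,3-dimethoxy-5-methyl-4H-pyran-4-one | COc1oc(CCCCCCCCC=C)c(C)c(=O)c1OC
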